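1. Slowness comes first: past its peak, the single product in the west flask falls, and the fall eases late in the run. It reads 19.2% at 10.0 min, bends at 22.6% near 25.0 min, then sinks.

| flask | starting material | reagent | capture agent | remark | time |
|---|---|---|---|---|---|
| west | 0.20 M | 0.10 M | 0.060 M | the very flask that is asked about, followed so far |  |
| south-east | 0.20 M | 0.10 M | 0.040 M | run made earlier |  |
| flask | 0.20 M | 0.100 M | 0.0600 M |  | 10 h |

- west (time / min: single product / %, tris adduct / %): 10.0: 19.2, 0; 15.0: 21.8, 0; 25.0: 22.6, 0.5; 40.0: 20.7, 1.1; 80.0: 15.5, 0.1; 120: 12.5, 0
- south-east (time / h: single product / %, tris adduct / %): 0.333: 23.2, 0.9; 0.500: 23.4, 0; 0.833: 21.4, 0.2; 1.33: 19.6, 0; 2.50: 16.0, 0.7; 4.00: 12.9, 0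

(scatter of a reading: 0.5 percentage points)

- equivalents of reagent to starting material, everything else as given, that leave most single product at 10 h
- the amount of single product then, in percent of the starting material charged
- the amount of single product with the amounts as given



2. I draw the fall as the reciprocal of the single product concentration. In the west run it rises 8.10 M⁻¹ from 40.0 min to 80.0 min, then 7.74 M⁻¹ up to 120 min. That is nearly straight.

3. A straight reciprocal is what two partners give when they meet one to one in equal amounts (second order, equal concentrations). This symmetric case is my zero.

4. I take the capture agent as the partner of the single product, and I assume the two equal in the west flask. Then the single product made there, free and captured together, matches the capture agent charge: 30.0% of the starting material charged. I call that share the output. Output minus capture charge, as a share of starting material, gives the level where I expect the curve to stop.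

5. The south-east run has the same charges of starting material and reagent, so I assume the same output there. Its level then reckons as 10.0%, and its last reading, 12.9%, still stands above it.

6. In my reckoning the level of the west flask is zero, so I let its line run on. The line's slope is 0.00330 M⁻¹ s⁻¹. Extended to 10 h, it gives me 3.70%. On the reagent question I commit to no number.

7. The forecast says 5%, and 45% at 2.5 equiv: “Extra reagent first fills the capture capacity, then raises the equilibrium.”

8. The flask gives 3.70%, and 8.27% at 0.958 equiv.

    starting material + reagent → single product (k = 0.00680 M⁻¹ s⁻¹)
    reagent + single product → bis adduct (k = 0.00760 M⁻¹ s⁻¹)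
    reagent + bis adduct → tris adduct (k = 0.00600 M⁻¹ s⁻¹)
    reagent + tris adduct → tetra adduct (k = 2.90 × 10⁻⁴ M⁻¹ s⁻¹)
    single product + capture agent → trapped intermediate (k = 0.00390 M⁻¹ s⁻¹)
    starting material + tris adduct → side product (k = 0.00840 M⁻¹ s⁻¹)

9. At 10.0 h, single product and trapped intermediate in the asked flask sum to 30.9% of the starting material charged, against my output of 30.0%. The neighbour flask differs from it in one charge, 0.024 M of capture agent, so with the same output its level reckons as 18.0%. Its capture agent is down to 0.43% of its own charge, and its trapped intermediate stands at 11.9% of the starting material charged. Its single product stands at 17.9%.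

The data stem from a simulated flask for substances that don't exist; scatter was added.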